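## Analysis of the target

The target is a biflavonoid in which a (2S)-flavanone (benzo ring A with 5-OH and 7-OMe, dihydropyranone ring C, para-phenylene ring B) is joined through a diaryl ether from the para oxygen of ring B to C3' of a 5,7,4'-trihydroxyflavone (benzo ring D, pyranone ring E, aryl ring F). The only stereocentre is C2 of ring C, S configured; it is benzylic, carries the ring oxygen O1 and lies beta to the C4 ketone. That position makes it fragile, because enolisation towards C3 can expel the ring A phenoxide in a retro-oxa-Michael opening to a 2'-hydroxychalcone whose reclosure is unselective, so bases, hot acid and harsh Lewis acids must be avoided once ring C and its ketone exist. Ring E is a vinylogous ester and does not tolerate alkoxides or organometallic reagents. Four phenols must be free at the end while the C7 methyl ether stays, so the two oxygens of ring A have to be told apart. The difficulty is therefore to set C2 with control, to keep it, and to build two different flavonoid halves on one diaryl ether without conditions that harm either. The strategy rests on the position of the C4 carbonyl: C4 is bonded to C4a of ring A, and C4a is flanked by C8a, which bears O1, and by C5, which bears oxygen. The C4–C4a bond can therefore be made last in ring C, by an aryl anion at C4a attacking a C4 carboxyl group after the C2–O1 ether centre is fixed in an open chain where no retro-Michael path exists, and the peri carbonyl created in this way later marks the C5 ether for selective cleavage.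

## Retrosynthetic reasoning

**30 to 29.** The last operation removes three benzyl groups and the C5 methyl group. Ring A is carried as the dimethyl ether because it then derives from a symmetric phenol. The C4 carbonyl and O5 chelate a boron Lewis acid, so only the C5 methyl ether is activated. The forward step must cleave four ethers without opening ring C.

**29 to 28, then to 21 and 26.** Ring E is cut at C2=C3 and at O1–C2. This leads back to the aryl ester 28, whose acyl ylide olefinates the ester carbonyl. The classical flavone syntheses use strong base, which would open ring C of the flavanone half; a neutral stabilised ylide does not. Ring E also has to be built after the organolithium step, because it would not survive it. Ester 28 divides into acid 21 and phosphorane 26. Compound 26 is traced through 24 and 23 to 22.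

**21 to 20 to 19.** The ring F carboxyl group is traced back to a dioxolane. In this masked form the carbon can pass through the hydride reduction, the hydroboration and the organolithium step without change.

**19 to 15 (key disconnection).** The C4–C4a bond is cut. This gives the beta-aryloxy acid 15, with bromine at the future C4a. A cut at O1–C2 would create the stereocentre in a reversible conjugate addition. A Friedel–Crafts closure would need acid that ionises the benzylic ether. The chosen cut leaves C2 untouched and exposes no ketone to base.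

**15 to 13 to 11.** The carboxyl carbon and C3 come from the vinyl group of the branched allyl ether 11, by anti-Markovnikov hydration and oxidation. This keeps every carbonyl away from the aryloxy centre until the acid is needed.

**11 to 7 and 9.** The C2–O1 bond is cut. The forward reaction is an iridium-catalysed asymmetric allylic etherification of the linear carbonate 7 with the phenoxide of 9. The ligand sets C2. Compound 9 comes from the symmetric phenol 8 by one ortho bromination.

**7 to 6, 5 and 4, then to 2 and 3.** The allylic carbonate is traced through alcohol 6 and cinnamate 5 to aldehyde 4. The diaryl ether of 4 is cut next to ring B, where a para formyl group activates fluoride displacement. The two aldehydes are distinguished by acetalising 1 to 2 before the coupling with 3.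

## Alternatives that were turned down

Alternative 1: This route builds ring A itself by cutting C4a–C8a.
- Forward key step: Mg(OMe)2 in methanol opens the lactone of the methoxypyranone A1. The opened chain then closes by Claisen attack of the C4a carbon on the ester carbon and gives the 2',6'-dihydroxy-4'-methoxychalcone A2.
- For it: the ring A pattern arrives already differentiated. The pyranone methoxy group becomes the C7 ether, and the two new phenols are equivalent, so no selective demethylation is needed. The flavone half is already present, which makes the route convergent.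
- Against it: the key step creates no stereocentre. Chalcone A2 would still need an enantioselective oxa-Michael closure. For a chalcone without extra activation that closure is reversible, and the base that closes ring C also reopens it.
- Against it: alkoxide conditions, and the polyanion chemistry needed to make A1, must coexist with ring E, which alkoxides open. The folding can also take an aldol course instead of the Claisen course.
- Comparison: alternative 1 is stronger on oxygen differentiation. The chosen route offers a catalyst-controlled C2 centre that is configurationally safe until the final steps.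

Alternative 2: This route cuts flavone rings D and E back to a tetraketide chain.
- Forward key step: Mg(OMe)2 opens the hydroxypyranone A3, Claisen closure forms ring D, and acid-induced dehydrative closure forms ring E. The product is the bromo flavone A4.
- For it: two rings form in one pot and ring D needs no protecting groups. On that point it is stronger than the chosen route, which needs two benzyl ethers there.
- Against it: the key step is spent on the achiral half, which routine chemistry reaches anyway. Ring C, the C2 centre and the differentiated ring A would all have to be built afterwards from the aryl bromide of A4. That would happen in the presence of the acidic, chelating 5,7-dihydroxy pattern of A4, so protection returns and the step count rises.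
- Against it: a tetraketide chain has several competing folding modes.
- Comparison: the chosen route puts its one risky step where the stereocentre-bearing ring is closed, and forms the flavone late under neutral conditions.

Alternative 3: This route cuts O1–C2.
- Forward key step: a cinchona-derived bifunctional thiourea cyclises the ring A phenol of the alkylidene beta-keto ester A5 onto the benzylidene carbon. The product is the trans (2S,3R) chromanone ester A6.
- For it: this is a direct asymmetric flavanone synthesis. It is convergent, and with benzyl protection throughout, its endgame is shorter and needs no methyl ether discrimination. On these points it is as strong as the chosen route or stronger.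
- Against it: ring A must first be desymmetrised into free OH, OBn and OMe at defined positions.
- Against it: the aroyl group of A5 has two ortho oxygens. It is twisted and hindered, which affects both the Knoevenagel assembly and the fit in the catalyst.
- Against it: the bond formed is the one that retro-oxa-Michael breaks. A6 has an acidic C3–H, and its ester must be removed with acid and heat without eroding C2.
- Comparison: the chosen route starts from a symmetric ring A phenol, sets C2 in an acyclic ether that cannot open, and closes ring C by a C–C bond that does not involve the stereocentre.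

Key step: step 10

Remark on the chemistry: the (Sa,Sc,Sc) phosphoramidite is assumed to give the S ether 11 in step 7, by the usual sense of induction with cinnamyl carbonates and aryloxides. If the sense is the opposite, the (Ra,Rc,Rc) ligand is used and nothing else changes.

## Route

Step 1
Reactants: 1 4-(benzyloxy)-3-hydroxybenzaldehyde
Product: 2 2-(benzyloxy)-5-(1,3-dioxolan-2-yl)phenol
Conditions: HOCH2CH2OH, p-TsOH·H2O (cat.), toluene, reflux, Dean–Stark
Reagents that add atoms: ethylene glycol, OCCO
Why: Acid-catalysed acetalisation with azeotropic water removal; the ring F aldehyde is masked as a dioxolane that is stable to base, hydride and alkyllithium, so the aldehyde introduced in step 2 is the only free one.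

Step 2
Reactants: 2 2-(benzyloxy)-5-(1,3-dioxolan-2-yl)phenol, 3 4-fluorobenzaldehyde
Product: 4 4-[2-(benzyloxy)-5-(1,3-dioxolan-2-yl)phenoxy]benzaldehyde
Conditions: K2CO3, DMF, 100 °C
Reagents that add atoms: none
Why: Nucleophilic aromatic substitution (SNAr) of fluoride activated by the para formyl group; this forms the diaryl ether between rings B and F, and the acetal is inert to carbonate.

Step 3
Reactants: 4 4-[2-(benzyloxy)-5-(1,3-dioxolan-2-yl)phenoxy]benzaldehyde
Product: 5 ethyl (E)-3-{4-[2-(benzyloxy)-5-(1,3-dioxolan-2-yl)phenoxy]phenyl}prop-2-enoate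
Conditions: (EtO)2P(O)CH2CO2Et, NaH, THF, 0 °C to rt
Reagents that add atoms: triethyl phosphonoacetate, CCOC(=O)CP(=O)(OCC)OCC
Why: Horner–Wadsworth–Emmons olefination of an aromatic aldehyde with a stabilised phosphonate should give the E cinnamate.

Step 4
Reactants: 5 ethyl (E)-3-{4-[2-(benzyloxy)-5-(1,3-dioxolan-2-yl)phenoxy]phenyl}prop-2-enoate
Product: 6 (E)-3-{4-[2-(benzyloxy)-5-(1,3-dioxolan-2-yl)phenoxy]phenyl}prop-2-en-1-ol
Conditions: i-Bu2AlH (2.5 equiv), CH2Cl2, −78 °C; aq. KNaC4H4O6
Reagents that add atoms: none
Why: 1,2-Reduction of the enoate by i-Bu2AlH at low temperature should give the allylic alcohol without touching the dioxolane or the benzyl ether.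

Step 5
Reactants: 6 (E)-3-{4-[2-(benzyloxy)-5-(1,3-dioxolan-2-yl)phenoxy]phenyl}prop-2-en-1-ol
Product: 7 (E)-3-{4-[2-(benzyloxy)-5-(1,3-dioxolan-2-yl)phenoxy]phenyl}prop-2-en-1-yl methyl carbonate
Conditions: ClCO2Me, pyridine, CH2Cl2, 0 °C
Reagents that add atoms: methyl chloroformate, COC(=O)Cl
Why: O-Acylation of the primary allylic alcohol gives the linear methyl carbonate, the standard electrophile for iridium-catalysed allylic substitution.

Step 6
Reactants: 8 3,5-dimethoxyphenol
Product: 9 2-bromo-3,5-dimethoxyphenol
Conditions: NBS (1.0 equiv), CH2Cl2, −78 to 0 °C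
Reagents that add atoms: N-bromosuccinimide, O=C1CCC(=O)N1Br
Why: Electrophilic aromatic bromination; the position ortho to the hydroxyl and para to a methoxy group is doubly activated and less hindered than the position between the two methoxy groups, and both ortho positions are equivalent by symmetry, so one monobromide should dominate and be separable from the minor isomer.

Step 7
Reactants: 7 (E)-3-{4-[2-(benzyloxy)-5-(1,3-dioxolan-2-yl)phenoxy]phenyl}prop-2-en-1-yl methyl carbonate, 9 2-bromo-3,5-dimethoxyphenol
Product: 11 2-{4-(benzyloxy)-3-[4-((1S)-1-(2-bromo-3,5-dimethoxyphenoxy)prop-2-en-1-yl)phenoxy]phenyl}-1,3-dioxolane, via lithium phenoxide 10 (not isolated)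
Conditions: 9, LiN(SiMe3)2, THF, 0 °C; then 7, [Ir(cod)Cl]2 (2 mol %), (Sa,Sc,Sc)-N,N-bis(1-phenylethyl) binaphthyl phosphoramidite (4 mol %), THF, 50 °C
Reagents that add atoms: none
Why: Iridium-catalysed asymmetric allylic etherification; the cyclometallated iridium phosphoramidite ionises the linear carbonate and the aryloxide attacks the aryl-substituted allyl terminus, giving the branched ether, and the ligand controls which face is attacked so that C2 is set as S; the aryl bromide is inert to this catalyst.

Step 8
Reactants: 11 2-{4-(benzyloxy)-3-[4-((1S)-1-(2-bromo-3,5-dimethoxyphenoxy)prop-2-en-1-yl)phenoxy]phenyl}-1,3-dioxolane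
Product: 13 (3S)-3-{4-[2-(benzyloxy)-5-(1,3-dioxolan-2-yl)phenoxy]phenyl}-3-(2-bromo-3,5-dimethoxyphenoxy)propan-1-ol, via B-alkyl-9-BBN 12 (not isolated)
Conditions: 9-BBN, THF, 0 °C to rt; then aq. NaOH, H2O2, 0 °C
Reagents that add atoms: hydrogen peroxide, OO
Why: Anti-Markovnikov hydroboration of the terminal alkene with the bulky 9-BBN followed by alkaline peroxide oxidation; boron ends up on the terminal carbon, two carbons away from the ether-bearing carbon, so no beta-alkoxy elimination is possible and the stereocentre is untouched. The borabicyclononane unit is carried only in 12 and is lost on oxidation, and the new hydroxyl oxygen comes from hydrogen peroxide.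

Step 9
Reactants: 13 (3S)-3-{4-[2-(benzyloxy)-5-(1,3-dioxolan-2-yl)phenoxy]phenyl}-3-(2-bromo-3,5-dimethoxyphenoxy)propan-1-ol
Product: 15 (3S)-3-{4-[2-(benzyloxy)-5-(1,3-dioxolan-2-yl)phenoxy]phenyl}-3-(2-bromo-3,5-dimethoxyphenoxy)propanoic acid, via aldehyde 14 (not isolated)
Conditions: TEMPO (cat.), NaClO2, NaOCl (cat.), MeCN/phosphate buffer pH 6.7, 35 °C
Reagents that add atoms: sodium chlorite, [Na+].[O-]Cl=O
Why: TEMPO-catalysed oxidation with chlorite as terminal oxidant; the beta-aryloxy aldehyde 14 is oxidised as it forms near neutral pH, which should suppress aryloxide elimination, acetal hydrolysis and ring chlorination.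

Step 10
Reactants: 15 (3S)-3-{4-[2-(benzyloxy)-5-(1,3-dioxolan-2-yl)phenoxy]phenyl}-3-(2-bromo-3,5-dimethoxyphenoxy)propanoic acid
Product: 19 (2S)-2-{4-[2-(benzyloxy)-5-(1,3-dioxolan-2-yl)phenoxy]phenyl}-5,7-dimethoxychroman-4-one, via bromo lithium carboxylate 16 (not isolated), via aryllithium carboxylate 17 (not isolated), via dilithium gem-diolate 18 (not isolated)
Conditions: n-BuLi (2.0–2.1 equiv), THF, −78 °C, then slowly to −20 °C; sat. aq. NH4Cl
Reagents that add atoms: none
Why: Parham cycloacylation: the first equivalent of n-BuLi deprotonates the acid to 16, the second exchanges the C4a bromine for lithium faster than any C–H deprotonation at −78 °C, and the aryllithium 17, held near the carboxylate by the three-atom tether, adds to the carboxylate carbon. Ring C closes in the 6-exo-trig mode (six-membered ring, carbonyl oxygen outside the ring) to the dilithium gem-diolate 18, which cannot collapse to the ketone before the aqueous quench. The closest known reaction type is the bromine–lithium exchange and cyclisation of 3-(2-bromoaryloxy)propanoic and 3-(2-bromoaryl)propanoic acids to chroman-4-ones and indanones. No stereocentre is formed; C2 is an ether carbon outside the bond-forming event, and because no enolisable ketone coexists with base, the retro-oxa-Michael path that would scramble it is closed. The step needs chemoselectivity: exchange and ring closure must outrun deprotonation of the benzylic C2–H and alpha-deprotonation of the carboxylate, which would expel the aryloxide. The low temperature, the fast exchange at a bromide flanked by two oxygens and the low acidity of a lithium carboxylate should secure this. Benzyl ether, dioxolane and diaryl ether are inert to n-BuLi at this temperature, and no excess n-BuLi is used, so none remains to add to the carboxylate on warming.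

Step 11
Reactants: 19 (2S)-2-{4-[2-(benzyloxy)-5-(1,3-dioxolan-2-yl)phenoxy]phenyl}-5,7-dimethoxychroman-4-one
Product: 20 4-(benzyloxy)-3-{4-[(2S)-5,7-dimethoxy-4-oxochroman-2-yl]phenoxy}benzaldehyde
Conditions: p-TsOH·H2O (cat.), acetone/H2O, rt
Reagents that add atoms: water, O
Why: Mild acid hydrolysis (transacetalisation) of an electron-rich aryl dioxolane; dilute acid at room temperature should not open ring C.

Step 12
Reactants: 20 4-(benzyloxy)-3-{4-[(2S)-5,7-dimethoxy-4-oxochroman-2-yl]phenoxy}benzaldehyde
Product: 21 4-(benzyloxy)-3-{4-[(2S)-5,7-dimethoxy-4-oxochroman-2-yl]phenoxy}benzoic acid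
Conditions: NaClO2, NaH2PO4, 2-methyl-2-butene, t-BuOH/THF/H2O, 0 °C to rt
Reagents that add atoms: sodium chlorite, [Na+].[O-]Cl=O
Why: Pinnick oxidation at weakly acidic pH leaves the flavanone centre alone; the alkene scavenger traps hypochlorous acid before it can chlorinate ring A.

Step 13
Reactants: 22 1-(2,4,6-trihydroxyphenyl)ethanone
Product: 23 1-[2,4-bis(benzyloxy)-6-hydroxyphenyl]ethanone
Conditions: BnBr (2.1 equiv), K2CO3, acetone, reflux
Reagents that add atoms: benzyl bromide, BrCc1ccccc1
Why: Williamson etherification; one ortho hydroxyl is hydrogen-bonded to the acetyl carbonyl and is the least nucleophilic, so dibenzylation should leave it free.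

Step 14
Reactants: 23 1-[2,4-bis(benzyloxy)-6-hydroxyphenyl]ethanone
Product: 24 1-[2,4-bis(benzyloxy)-6-hydroxyphenyl]-2-bromoethanone
Conditions: CuBr2 (2 equiv), EtOAc/CHCl3, reflux
Reagents that add atoms: copper dibromide, Br[Cu]Br
Why: Alpha-bromination of an aryl methyl ketone through its copper-bound enol, the classical method for hydroxyacetophenones, which favours the side chain over the activated ring.

Step 15
Reactants: 24 1-[2,4-bis(benzyloxy)-6-hydroxyphenyl]-2-bromoethanone
Product: 26 1-[2,4-bis(benzyloxy)-6-hydroxyphenyl]-2-(triphenyl-λ5-phosphanylidene)ethanone, via phosphonium bromide 25 (not isolated)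
Conditions: PPh3, toluene, 60 °C; then aq. Na2CO3, CH2Cl2, rt
Reagents that add atoms: triphenylphosphine, c1ccc(cc1)P(c1ccccc1)c1ccccc1
Why: SN2 displacement by the neutral phosphine forms the phenacylphosphonium salt without the base that would cyclise the bromoketone to a benzofuranone; carbonate then gives the stabilised acyl ylide.

Step 16
Reactants: 21 4-(benzyloxy)-3-{4-[(2S)-5,7-dimethoxy-4-oxochroman-2-yl]phenoxy}benzoic acid, 26 1-[2,4-bis(benzyloxy)-6-hydroxyphenyl]-2-(triphenyl-λ5-phosphanylidene)ethanone
Product: 28 3,5-bis(benzyloxy)-2-[(triphenyl-λ5-phosphanylidene)acetyl]phenyl 4-(benzyloxy)-3-{4-[(2S)-5,7-dimethoxy-4-oxochroman-2-yl]phenoxy}benzoate, via aroyl chloride 27 (not isolated)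
Conditions: (COCl)2, DMF (cat.), CH2Cl2, 0 °C to rt; then 26, pyridine, CH2Cl2, 0 °C to rt; aq. NaHCO3 wash
Reagents that add atoms: none
Why: Acid chloride formation and O-acylation of the ylide phenol in pyridine, the known entry to O-aroyl phenacylidene phosphoranes; pyridine is too weak a base to enolise the flavanone.

Step 17
Reactants: 28 3,5-bis(benzyloxy)-2-[(triphenyl-λ5-phosphanylidene)acetyl]phenyl 4-(benzyloxy)-3-{4-[(2S)-5,7-dimethoxy-4-oxochroman-2-yl]phenoxy}benzoate
Product: 29 (2S)-2-{4-[2-(benzyloxy)-5-(5,7-bis(benzyloxy)-4-oxo-4H-chromen-2-yl)phenoxy]phenyl}-5,7-dimethoxychroman-4-one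
Conditions: toluene, reflux
Reagents that add atoms: none
Why: Intramolecular Wittig olefination of the ester carbonyl by the neighbouring acyl ylide closes ring E and gives the flavone under neutral conditions, so C2 of ring C is not exposed to base.

Step 18
Reactants: 29 (2S)-2-{4-[2-(benzyloxy)-5-(5,7-bis(benzyloxy)-4-oxo-4H-chromen-2-yl)phenoxy]phenyl}-5,7-dimethoxychroman-4-one
Product: 30 (2S)-2-{4-[5-(5,7-dihydroxy-4-oxo-4H-chromen-2-yl)-2-hydroxyphenoxy]phenyl}-5-hydroxy-7-methoxychroman-4-one
Conditions: BCl3 (excess), pentamethylbenzene, CH2Cl2, −78 to 0 °C; then MeOH, aq. NaHCO3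
Reagents that add atoms: none
Why: Lewis-acid ether cleavage; BCl3 removes aryl benzyl ethers at low temperature with the arene as benzyl cation trap, and cleaves only the methyl ether whose oxygen chelates boron together with the C4 carbonyl (C5), so the C7 methyl ether should remain.

## Compound list

1 | 4-(benzyloxy)-3-hydroxybenzaldehyde | O=Cc1ccc(OCc2ccccc2)c(O)c1 | starting material
2 | 2-(benzyloxy)-5-(1,3-dioxolan-2-yl)phenol | Oc1cc(C2OCCO2)ccc1OCc1ccccc1 | intermediate
3 | 4-fluorobenzaldehyde | O=Cc1ccc(F)cc1 | starting material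
4 | 4-[2-(benzyloxy)-5-(1,3-dioxolan-2-yl)phenoxy]benzaldehyde | O=Cc1ccc(Oc2cc(C3OCCO3)ccc2OCc2ccccc2)cc1 | intermediate
5 | ethyl (E)-3-{4-[2-(benzyloxy)-5-(1,3-dioxolan-2-yl)phenoxy]phenyl}prop-2-enoate | CCOC(=O)/C=C/c1ccc(Oc2cc(C3OCCO3)ccc2OCc2ccccc2)cc1 | intermediate
6 | (E)-3-{4-[2-(benzyloxy)-5-(1,3-dioxolan-2-yl)phenoxy]phenyl}prop-2-en-1-ol | OC/C=C/c1ccc(Oc2cc(C3OCCO3)ccc2OCc2ccccc2)cc1 | intermediate
7 | (E)-3-{4-[2-(benzyloxy)-5-(1,3-dioxolan-2-yl)phenoxy]phenyl}prop-2-en-1-yl methyl carbonate | COC(=O)OC/C=C/c1ccc(Oc2cc(C3OCCO3)ccc2OCc2ccccc2)cc1 | intermediate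
8 | 3,5-dimethoxyphenol | COc1cc(O)cc(OC)c1 | starting material
9 | 2-bromo-3,5-dimethoxyphenol | COc1cc(O)c(Br)c(OC)c1 | intermediate
10 | lithium 2-bromo-3,5-dimethoxyphenoxide | [Li+].[O-]c1cc(OC)cc(OC)c1Br | intermediate
11 | 2-{4-(benzyloxy)-3-[4-((1S)-1-(2-bromo-3,5-dimethoxyphenoxy)prop-2-en-1-yl)phenoxy]phenyl}-1,3-dioxolane | COc1cc(OC)c(Br)c(c1)O[C@H](c1ccc(Oc2cc(C3OCCO3)ccc2OCc2ccccc2)cc1)C=C | intermediate
12 | 9-[(3S)-3-{4-[2-(benzyloxy)-5-(1,3-dioxolan-2-yl)phenoxy]phenyl}-3-(2-bromo-3,5-dimethoxyphenoxy)propyl]-9-borabicyclo[3.3.1]nonane | COc1cc(OC)c(Br)c(c1)O[C@H](c1ccc(Oc2cc(C3OCCO3)ccc2OCc2ccccc2)cc1)CCB1C2CCCC1CCC2 | intermediate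
13 | (3S)-3-{4-[2-(benzyloxy)-5-(1,3-dioxolan-2-yl)phenoxy]phenyl}-3-(2-bromo-3,5-dimethoxyphenoxy)propan-1-ol | COc1cc(OC)c(Br)c(c1)O[C@H](c1ccc(Oc2cc(C3OCCO3)ccc2OCc2ccccc2)cc1)CCO | intermediate
14 | (3S)-3-{4-[2-(benzyloxy)-5-(1,3-dioxolan-2-yl)phenoxy]phenyl}-3-(2-bromo-3,5-dimethoxyphenoxy)propanal | COc1cc(OC)c(Br)c(c1)O[C@H](c1ccc(Oc2cc(C3OCCO3)ccc2OCc2ccccc2)cc1)CC=O | intermediate
15 | (3S)-3-{4-[2-(benzyloxy)-5-(1,3-dioxolan-2-yl)phenoxy]phenyl}-3-(2-bromo-3,5-dimethoxyphenoxy)propanoic acid | COc1cc(OC)c(Br)c(c1)O[C@H](c1ccc(Oc2cc(C3OCCO3)ccc2OCc2ccccc2)cc1)CC(=O)O | intermediate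
16 | lithium (3S)-3-{4-[2-(benzyloxy)-5-(1,3-dioxolan-2-yl)phenoxy]phenyl}-3-(2-bromo-3,5-dimethoxyphenoxy)propanoate | COc1cc(OC)c(Br)c(c1)O[C@H](c1ccc(Oc2cc(C3OCCO3)ccc2OCc2ccccc2)cc1)CC(=O)[O-].[Li+] | intermediate
17 | lithium (3S)-3-{4-[2-(benzyloxy)-5-(1,3-dioxolan-2-yl)phenoxy]phenyl}-3-(2-lithio-3,5-dimethoxyphenoxy)propanoate | COc1cc(OC)c([Li])c(c1)O[C@H](c1ccc(Oc2cc(C3OCCO3)ccc2OCc2ccccc2)cc1)CC(=O)[O-].[Li+] | intermediate
18 | dilithium (2S)-2-{4-[2-(benzyloxy)-5-(1,3-dioxolan-2-yl)phenoxy]phenyl}-5,7-dimethoxychromane-4,4-bis(olate) | COc1cc(OC)c2c(c1)O[C@H](c1ccc(Oc3cc(C4OCCO4)ccc3OCc3ccccc3)cc1)CC2([O-])[O-].[Li+].[Li+] | intermediate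
19 | (2S)-2-{4-[2-(benzyloxy)-5-(1,3-dioxolan-2-yl)phenoxy]phenyl}-5,7-dimethoxychroman-4-one | COc1cc(OC)c2c(c1)O[C@H](c1ccc(Oc3cc(C4OCCO4)ccc3OCc3ccccc3)cc1)CC2=O | intermediate
20 | 4-(benzyloxy)-3-{4-[(2S)-5,7-dimethoxy-4-oxochroman-2-yl]phenoxy}benzaldehyde | COc1cc(OC)c2c(c1)O[C@H](c1ccc(Oc3cc(C=O)ccc3OCc3ccccc3)cc1)CC2=O | intermediate
21 | 4-(benzyloxy)-3-{4-[(2S)-5,7-dimethoxy-4-oxochroman-2-yl]phenoxy}benzoic acid | COc1cc(OC)c2c(c1)O[C@H](c1ccc(Oc3cc(C(=O)O)ccc3OCc3ccccc3)cc1)CC2=O | intermediate
22 | 1-(2,4,6-trihydroxyphenyl)ethanone | CC(=O)c1c(O)cc(O)cc1O | starting material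
23 | 1-[2,4-bis(benzyloxy)-6-hydroxyphenyl]ethanone | CC(=O)c1c(O)cc(OCc2ccccc2)cc1OCc1ccccc1 | intermediate
24 | 1-[2,4-bis(benzyloxy)-6-hydroxyphenyl]-2-bromoethanone | BrCC(=O)c1c(O)cc(OCc2ccccc2)cc1OCc1ccccc1 | intermediate
25 | {2-[2,4-bis(benzyloxy)-6-hydroxyphenyl]-2-oxoethyl}triphenylphosphonium bromide | [Br-].O=C(C[P+](c1ccccc1)(c1ccccc1)c1ccccc1)c1c(O)cc(OCc2ccccc2)cc1OCc1ccccc1 | intermediate
26 | 1-[2,4-bis(benzyloxy)-6-hydroxyphenyl]-2-(triphenyl-λ5-phosphanylidene)ethanone | O=C(C=P(c1ccccc1)(c1ccccc1)c1ccccc1)c1c(O)cc(OCc2ccccc2)cc1OCc1ccccc1 | intermediate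
27 | 4-(benzyloxy)-3-{4-[(2S)-5,7-dimethoxy-4-oxochroman-2-yl]phenoxy}benzoyl chloride | COc1cc(OC)c2c(c1)O[C@H](c1ccc(Oc3cc(C(=O)Cl)ccc3OCc3ccccc3)cc1)CC2=O | intermediate
28 | 3,5-bis(benzyloxy)-2-[(triphenyl-λ5-phosphanylidene)acetyl]phenyl 4-(benzyloxy)-3-{4-[(2S)-5,7-dimethoxy-4-oxochroman-2-yl]phenoxy}benzoate | COc1cc(OC)c2c(c1)O[C@H](c1ccc(Oc3cc(C(=O)Oc4cc(OCc5ccccc5)cc(OCc5ccccc5)c4C(=O)C=P(c4ccccc4)(c4ccccc4)c4ccccc4)ccc3OCc3ccccc3)cc1)CC2=O | intermediate
29 | (2S)-2-{4-[2-(benzyloxy)-5-(5,7-bis(benzyloxy)-4-oxo-4H-chromen-2-yl)phenoxy]phenyl}-5,7-dimethoxychroman-4-one | COc1cc(OC)c2c(c1)O[C@H](c1ccc(Oc3cc(-c4cc(=O)c5c(OCc6ccccc6)cc(OCc6ccccc6)cc5o4)ccc3OCc3ccccc3)cc1)CC2=O | intermediate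
30 | (2S)-2-{4-[5-(5,7-dihydroxy-4-oxo-4H-chromen-2-yl)-2-hydroxyphenoxy]phenyl}-5-hydroxy-7-methoxychroman-4-one | COc1cc(O)c2c(c1)O[C@H](c1ccc(Oc3cc(-c4cc(=O)c5c(O)cc(O)cc5o4)ccc3O)cc1)CC2=O | target

## Step count and least certain steps

Total: 18 steps. Longest linear sequence: 14 steps (steps 1–5, 7–12, 16–18).

The key step, step 10, is the least certain. The aryllithium may be quenched by proton transfer from the benzylic C2–H through a five-membered transition state, followed by Wittig-type rearrangement. The addition to the poorly electrophilic lithium carboxylate may be slow at a doubly ortho-substituted aryllithium, and the aryllithium may be alkylated by the bromobutane formed in the exchange. The fallback sets out from 15 and returns at 19. Acid 15 is coupled with N,O-dimethylhydroxylamine hydrochloride (EDC·HCl, N-methylmorpholine, CH2Cl2) to the Weinreb amide (3S)-3-{4-[2-(benzyloxy)-5-(1,3-dioxolan-2-yl)phenoxy]phenyl}-3-(2-bromo-3,5-dimethoxyphenoxy)-N-methoxy-N-methylpropanamide F1. Exchange with t-BuLi (2 equiv, THF, −100 to −78 °C) then lets the aryllithium close onto a neutral, chelating acyl donor. The ketone is again released only on quench, now from a monoanionic intermediate and at lower temperature, and 19 results.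

In step 7, the donor para-aryloxy group and the hindered ortho-brominated aryloxide may lower the branched selectivity, and reversible ionisation of the product ether may erode the enantiomeric purity. The fallback sets out from 4 and returns at 15. Asymmetric allylation of 4 with the antipode of (Ipc)2B(allyl) that delivers the R carbinol gives (R)-1-{4-[2-(benzyloxy)-5-(1,3-dioxolan-2-yl)phenoxy]phenyl}but-3-en-1-ol F2. Mitsunobu etherification with 9 (PPh3, DIAD, toluene, 0 °C) inverts the carbinol centre and gives 2-{4-(benzyloxy)-3-[4-((1S)-1-(2-bromo-3,5-dimethoxyphenoxy)but-3-en-1-yl)phenoxy]phenyl}-1,3-dioxolane F3. Cleavage of the terminal alkene (OsO4 cat., NaIO4, 2,6-lutidine, dioxane/H2O) gives aldehyde 14, and chlorite oxidation of 14 gives 15.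

In step 6, bromination may also occur para to the hydroxyl, between the methoxy groups, and a second bromination may follow. Both would cost material and require a separation of isomers. The fallback sets out from 8 and returns at 9. Carbamoylation of 8 (ClC(O)NEt2, K2CO3, MeCN) gives 3,5-dimethoxyphenyl N,N-diethylcarbamate F4. Directed ortho-lithiation (s-BuLi, TMEDA, THF, −78 °C) occurs at the position between the carbamate and a methoxy group, and quenching with BrCCl2CCl2Br gives 2-bromo-3,5-dimethoxyphenyl N,N-diethylcarbamate F5. Hydrolysis (NaOH, EtOH, reflux) gives 9 with unambiguous regiochemistry.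

In step 17 (with step 16), the ylide carbon may be acylated in competition with the phenol, and olefination of the electron-rich benzoate carbonyl may be slow, so that acyl transfer or thermal erosion at C2 intervenes. The fallback sets out from 23 and 27 (made from 21 as in step 16) and returns at 29. Ketone 23 is converted with LiN(SiMe3)2 (2.0 equiv, THF, −78 °C) into its phenoxide enolate, and this solution is added slowly to 27 at −78 °C, so that the acid chloride is always in excess over base. The C-acylation gives 1-[2,4-bis(benzyloxy)-6-hydroxyphenyl]-3-(4-(benzyloxy)-3-{4-[(2S)-5,7-dimethoxy-4-oxochroman-2-yl]phenoxy}phenyl)propane-1,3-dione F6. Acid cyclodehydration (p-TsOH, toluene, 80 °C) gives 29. Low temperature, inverse addition and the fast consumption of the enolate are meant to limit base contact with ring C.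

In step 18, cleavage of the four ethers may be incomplete or unselective, and the Lewis acid may open ring C at the benzylic C2–O1 bond, with loss of configuration. The fallback sets out from 29 and returns at 30. Hydrogenolysis (H2, Pd(OH)2/C, THF/EtOAc, rt) removes the three benzyl groups and gives (2S)-2-{4-[5-(5,7-dihydroxy-4-oxo-4H-chromen-2-yl)-2-hydroxyphenoxy]phenyl}-5,7-dimethoxychroman-4-one F7. The chelated C5 methyl ether of F7 is then cleaved with the milder MgI2 (etherate, THF, 60 °C) to give 30.

## Further compounds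

F1 | step 10 | (3S)-3-{4-[2-(benzyloxy)-5-(1,3-dioxolan-2-yl)phenoxy]phenyl}-3-(2-bromo-3,5-dimethoxyphenoxy)-N-methoxy-N-methylpropanamide | COc1cc(OC)c(Br)c(c1)O[C@H](c1ccc(Oc2cc(C3OCCO3)ccc2OCc2ccccc2)cc1)CC(=O)N(C)OC
F2 | step 7 | (R)-1-{4-[2-(benzyloxy)-5-(1,3-dioxolan-2-yl)phenoxy]phenyl}but-3-en-1-ol | O[C@@H](c1ccc(Oc2cc(C3OCCO3)ccc2OCc2ccccc2)cc1)CC=C
F3 | step 7 | 2-{4-(benzyloxy)-3-[4-((1S)-1-(2-bromo-3,5-dimethoxyphenoxy)but-3-en-1-yl)phenoxy]phenyl}-1,3-dioxolane | COc1cc(OC)c(Br)c(c1)O[C@H](c1ccc(Oc2cc(C3OCCO3)ccc2OCc2ccccc2)cc1)CC=C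
F4 | step 6 | 3,5-dimethoxyphenyl N,N-diethylcarbamate | CCN(CC)C(=O)Oc1cc(OC)cc(OC)c1
F5 | step 6 | 2-bromo-3,5-dimethoxyphenyl N,N-diethylcarbamate | CCN(CC)C(=O)Oc1cc(OC)cc(OC)c1Br
F6 | step 17 | 1-[2,4-bis(benzyloxy)-6-hydroxyphenyl]-3-(4-(benzyloxy)-3-{4-[(2S)-5,7-dimethoxy-4-oxochroman-2-yl]phenoxy}phenyl)propane-1,3-dione | COc1cc(OC)c2c(c1)O[C@H](c1ccc(Oc3cc(C(=O)CC(=O)c4c(O)cc(OCc5ccccc5)cc4OCc4ccccc4)ccc3OCc3ccccc3)cc1)CC2=O
F7 | step 18 | (2S)-2-{4-[5-(5,7-dihydroxy-4-oxo-4H-chromen-2-yl)-2-hydroxyphenoxy]phenyl}-5,7-dimethoxychroman-4-one | COc1cc(OC)c2c(c1)O[C@H](c1ccc(Oc3cc(-c4cc(=O)c5c(O)cc(O)cc5o4)ccc3O)cc1)CC2=O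
A1 | alternative 1 | 6-[(E)-4-{4-[2-(benzyloxy)-5-(5,7-bis(benzyloxy)-4-oxo-4H-chromen-2-yl)phenoxy]phenyl}-2-oxobut-3-en-1-yl]-4-methoxy-2H-pyran-2-one | COc1cc(CC(=O)/C=C/c2ccc(Oc3cc(-c4cc(=O)c5c(OCc6ccccc6)cc(OCc6ccccc6)cc5o4)ccc3OCc3ccccc3)cc2)oc(=O)c1
A2 | alternative 1 | (E)-3-{4-[2-(benzyloxy)-5-(5,7-bis(benzyloxy)-4-oxo-4H-chromen-2-yl)phenoxy]phenyl}-1-(2,6-dihydroxy-4-methoxyphenyl)prop-2-en-1-one | COc1cc(O)c(C(=O)/C=C/c2ccc(Oc3cc(-c4cc(=O)c5c(OCc6ccccc6)cc(OCc6ccccc6)cc5o4)ccc3OCc3ccccc3)cc2)c(O)c1
A3 | alternative 2 | 6-{4-[4-(benzyloxy)-3-(4-bromophenoxy)phenyl]-2,4-dioxobutyl}-4-hydroxy-2H-pyran-2-one | O=C(CC(=O)Cc1cc(O)cc(=O)o1)c1ccc(OCc2ccccc2)c(Oc2ccc(Br)cc2)c1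
A4 | alternative 2 | 2-[4-(benzyloxy)-3-(4-bromophenoxy)phenyl]-5,7-dihydroxy-4H-chromen-4-one | O=c1cc(-c2ccc(OCc3ccccc3)c(Oc3ccc(Br)cc3)c2)oc2cc(O)cc(O)c12
A5 | alternative 3 | tert-butyl 2-[2-(benzyloxy)-6-hydroxy-4-methoxybenzoyl]-3-{4-[2-(benzyloxy)-5-(5,7-bis(benzyloxy)-4-oxo-4H-chromen-2-yl)phenoxy]phenyl}prop-2-enoate (alkene geometry not fixed) | COc1cc(O)c(C(=O)C(=Cc2ccc(Oc3cc(-c4cc(=O)c5c(OCc6ccccc6)cc(OCc6ccccc6)cc5o4)ccc3OCc3ccccc3)cc2)C(=O)OC(C)(C)C)c(OCc2ccccc2)c1
A6 | alternative 3 | tert-butyl trans-(2S,3R)-5-(benzyloxy)-2-{4-[2-(benzyloxy)-5-(5,7-bis(benzyloxy)-4-oxo-4H-chromen-2-yl)phenoxy]phenyl}-7-methoxy-4-oxochromane-3-carboxylate | COc1cc(OCc2ccccc2)c2c(c1)O[C@H](c1ccc(Oc3cc(-c4cc(=O)c5c(OCc6ccccc6)cc(OCc6ccccc6)cc5o4)ccc3OCc3ccccc3)cc1)[C@@H](C(=O)OC(C)(C)C)C2=O
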